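The runs are simulated from invented constants; the scatter is artificial.

The choice here is to scale a measured curve to the maple charge, not to write a rate law first.

| flask | Q | X | time |
|---|---|---|---|
| cedar | 0.0500 M | 0.150 M |  |
| birch | 0.0500 M | 0.300 M |  |
| elm | 0.150 M | 0.150 M |  |
| maple | 0.100 M | 0.0500 M | 180 s |

| run | time / s | [G] / M |
|---|---|---|
| cedar run | 26 | 0.00417 |
| cedar run | 51 | 0.00777 |
| cedar run | 77 | 0.01077 |
| cedar run | 100 | 0.01270 |
| cedar run | 130 | 0.01558 |
| cedar run | 150 | 0.01747 |
| cedar run | 180 | 0.01880 |
| birch run | 26 | 0.00604 |
| birch run | 51 | 0.01113 |
| birch run | 77 | 0.01506 |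
| birch run | 100 | 0.01833 |
| birch run | 130 | 0.02193 |
| birch run | 150 | 0.02358 |
| birch run | 180 | 0.02549 |
| elm run | 26 | 0.00822 |
| elm run | 51 | 0.01498 |
| elm run | 77 | 0.02097 |
| elm run | 100 | 0.02556 |
| elm run | 130 | 0.03132 |
| elm run | 150 | 0.03437 |
| elm run | 180 | 0.03768 |

(scatter of a reading: 2 × 10⁻⁴ M)

- Overall: Q + X -> G.
- Constant volume, constant temperature.
- Bound and free are read together.
- "The second partner" is X.
- An order is taken over about fifteen percent of the charge, up and down.

* the power of [Q] that the first rate follows, about the charge of the cedar run; measure it at two percent of Q made into G (one fixed amount of G, the same in the runs compared)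
* the power of [X] that the first rate follows, about the charge of the cedar run; measure it at two percent of Q made into G
* G in the maple run at 180 s, as a share of the Q charged

1. The ladder of rates begins with the first reading of each run. G divided by time gives 0.316 mM s⁻¹ in elm, 0.232 mM s⁻¹ in birch and 0.160 mM s⁻¹ in cedar, so elm runs faster than birch, and birch faster than cedar.

2. Between cedar and elm, [Q] changes while [X] stays the same, and the slopes give a power of 0.618. Between cedar and birch, [X] changes while [Q] stays the same, and the power reads 0.535. These are readings across wide steps in charge.

3. For maple, the two powers give 0.853. This is the charge scale: the ratio of Q charges raised to the Q power, times the ratio of X charges raised to the X power, taken here as the factor that carries the cedar curve to a new charge. The estimate therefore puts maple on the bottom rung, at 0.137 mM s⁻¹, slower than the other first readings.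

4. The first answer scales the cedar reading at 180 s to 0.0160 M, or 16.0% of the Q charged.

5. That answer goes back in once. X is the limiting reagent of maple, at 0.0500 M against 0.100 M of Q. By the two powers, the remaining charges put the rate at 0.696 of its start in cedar and 0.730 in maple. Taking the geometric mean of that gain raises G to 0.0164 M, or 16.4%.

6. The forecast gives 0.74 (0.6 to 0.88) as the order in Q, 0.65 (0.52 to 0.8) as the order in X, and 13% (11.2% to 14.8%) for maple. Its ground: “Rates fall faster than depletion explains”. The reckoning above differs, standing higher for maple.

7. The simulation gives 0.67 as the order in Q, 0.58 as the order in X, and 15.7% for maple. All of the forecast's values count as right within the tolerance of the question, although the maple share lies above the forecast's own high end.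

    Q + X ⇌ G (0.2140 M⁻¹ s⁻¹, 0.003270 s⁻¹)
    2 X ⇌ X2, settled at all times (42.40 M⁻¹)
    2 Q ⇌ Q2, settled at all times (27.40 M⁻¹)

The maple run gives 15.7% against 16.4% from the charge scale. For birch the scale is 1.45, built from the first birch reading itself, which turns the 94.1 s cedar takes to reach a quarter of its Q into 64.9 s, against 59.4 s in the birch run. The pairings of X to X2 and of Q to Q2 hold down G in the maple run: the maple run stands at 15.7%, but at 27.4% without the pairing to X2 and 30.7% without the pairing to Q2.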